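**Slow feeds.** A slow feed spreads a charge over 15 h, and the question is how many links stand at the end while one partner waits in the flask.

| flask | first end groups | second end groups | remark | time |
|---|---|---|---|---|
| autumn | 16 mM | 15.7 mM | run made earlier |  |
| midnight | 32 mM | 15.7 mM | run made earlier |  |
| birch | 16 mM (fed, over 15 h) | 15.7 mM | all else is in the flask from the start; the feed brings no volume worth counting | 20 h |
| alder | 16 mM | 15.7 mM | everything together at the start | 20 h |
| maple | 16 mM | 15.7 mM (fed, over 15 h) | all else is in the flask from the start; the feed brings no volume worth counting | 20 h |

| run | time / h | links / % |
|---|---|---|
| autumn | 1.00 | 7 |
| autumn | 2.00 | 17 |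
| autumn | 5.00 | 24 |
| autumn | 12.0 | 29 |
| midnight | 1.50 | 9 |
| midnight | 3.00 | 15 |
| midnight | 5.00 | 19 |
| midnight | 6.00 | 20 |

(readings scatter by 1.5 percentage points)

- which flask leads in amount of links, in percent of the first end groups charged ("all alike" within 1.5 percentage points) (birch / alder / maple / all alike)
- how much links is there at the end, in percent of the first end groups charged: birch
- how much links is there at the end, in percent of the first end groups charged: alder
- how much links is there at the end, in percent of the first end groups charged: maple

- the numbers in the tables scatter with a standard deviation of 1.5 percentage points

**Bench rule.** Alder has the charges of the autumn run, where the second end groups are the limiting reagent, so I count by them. The link share, the links at the last reading per second end group charged, is 29.6 % in the autumn run. Held for alder, it gives 29.0 % of the first end groups.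

**Its border.** The rise time, last reading over early slope, reads 3.41 h in the autumn run and 3.33 h in the midnight run. With twice the first end groups the clock stays about the same, so I read it as the lifetime of free second end groups, which were charged alike in both runs. The feed lasts 4.40 rise times, so the rule needs checking in the fed flasks. In maple each second end group arrives among first end groups and lives its rise time there, so I keep the share and expect 29.0 % again. In birch the second end groups wait from the start while first end groups trickle in, so I shrink the overlap by the rise time over the feed time, 0.227, and reckon 6.60 %.

**The forecast.** It says all alike, with birch 27.5 %, alder 28.5 % and maple 27.5 %, on the ground that “This suggests a reversible link”. It parts from my reckoning on birch.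

**The flasks.** The lead goes to alder, with birch 17.7 %, alder 34.8 % and maple 26.3 %.

    2 first end groups → homo dimer (k = 1.80 L mol⁻¹ h⁻¹)
    second end groups → decomposed reagent (k = 0.130 h⁻¹)
    first end groups + second end groups ⇌ links + by-product (K = 34.0, k = 7.20 L mol⁻¹ h⁻¹)
    first end groups + by-product → side product (k = 0.680 L mol⁻¹ h⁻¹)

Birch lies between my 6.60 % and the forecast's 27.5 %, and alder's link share is 35.5 %, above the 29.6 % carried. In alder at 3.44 h, second end groups have a half-life of 5.3 h on the path to decomposed reagent against 9.3 h by the forward link step. At 20.0 h these stand at 5.3 h and 19 h, with 2.6 % of the charged second end groups left unbound. In a further flask, like alder but charged with 6.3 mM of second end groups, the carried share gives 11.6 % of the first end groups, and that flask holds 15.4 %.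

(The data are simulated for an exercise; the scatter is artificial.)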